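(The runs are calculated for substances that don't exist.)

Percent of the charge was the wrong unit for these runs, so I turned the readings into molar concentrations.

| setting | ochre | grey | flask |
|---|---|---|---|
| solid substrate | 0.070 M | 0.11 M | 0.050 M |
| coupling partner | 0.045 M | 0.045 M | 0.0450 M |
| free catalyst | 5 mM | 5 mM | 5.0 mM |
| second catalyst | 1 mM | 1 mM | 1.0 mM |
| remark | run made earlier | run made earlier |  |
| time |  |  | 80 min |

| run | time / min | product / % | starting material / % |
|---|---|---|---|
| ochre | 5.00 | 0.1 | 0.4 |
| ochre | 15.0 | 0.7 | 3.3 |
| ochre | 25.0 | 0 | 2.2 |
| ochre | 40.0 | 0.9 | 3.5 |
| ochre | 60.0 | 3.1 | 3.7 |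
| ochre | 80.0 | 5.0 | 4.3 |
| ochre | 90.0 | 5.0 | 4.1 |
| grey | 8.00 | 0 | 1.3 |
| grey | 12.0 | 0 | 1.7 |
| grey | 20.0 | 0.8 | 2.4 |
| grey | 25.0 | 0.5 | 2.6 |
| grey | 40.0 | 0.9 | 2.1 |
| grey | 60.0 | 1.7 | 2.8 |
| grey | 90.0 | 2.9 | 2.7 |

(scatter of a reading: 0.5 percentage points)

- solid, in amounts per volume of the solution: solid substrate
- at the start none of the solid substrate is in solution
- starting material means what is dissolved; the solid is not counted in it
- starting material is what solid substrate becomes in solution

- how much product there is at 80 min, in percent of the solid substrate charged
- concentration of starting material in solution at 80 min, in percent of saturation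

First I asked whether the dissolved level followed the solid charged. The grey run held 1.57 times the solid of the ochre run, yet at 90.0 min the ochre run read 2.87 mM of starting material and the grey run 2.97 mM.

Then I asked the same of product. At that time the ochre run read 3.50 mM and the grey run 3.19 mM, so, with the other charges equal in these two runs, product looked zero order in the solid charged.

Last I asked whether this flask would keep its solid. The ochre run read 6.51 mM of starting material and product together at 80.0 min, less than the 0.050 M charged here, so, unless much had gone into forms that were not read, I expected solid to remain.

I therefore carried one quantity, 3.50 mM, read from the ochre run: the product concentration reached by that time with solid present. Divided by this flask's charge, it gave me 7.00 %. I expected a similar dissolved level, and I put no figure of my own on saturation.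

The forecast stood on similar ground, “product depends on dissolved material, not on solid charged”, but gave less product than I did: 5.6 %, with the solution at 85 % of saturation.

The flask gave 7.17 % of product and stood at 67.3 % of saturation.

    starting material + free catalyst ⇌ free catalyst + open intermediate (K = 1.70, k = 0.240 /M/s)
    second catalyst + open intermediate ⇌ catalyst intermediate (K = 52.0 /M, k = 24.0 /M/s)
    coupling partner + catalyst intermediate → second catalyst + product (k = 0.200 /M/s)
    solid substrate ⇌ starting material, rate k4*(cs4 - [starting material]) while solid is left; crystals form when [starting material] > cs4 (solubility = 4.30 mM, k = 0.00100 /s)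

Saturation was 4.3 mM, and the flask held 2.89 mM of starting material at 80 min, less than saturation. In the neighbouring flask with 0.013 M of solid substrate, the carried 3.50 mM gave 26.9 %; that flask gave 27.6 %, with 25.8 % still solid.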